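We have 4 questions, and each one is about E at the end of a run.

common to all: Z 10 mM; time 3.0 h

| run | temperature |
|---|---|
| delta | 20 °C |
| theta | 45 °C |
| eta | 70 °C |

    E → D (k1 = 0.28 h⁻¹, Ea1 = 87.0 kJ mol⁻¹)
    D ⇌ G (K2 = 4.2, k2 = 0.30 h⁻¹, Ea2 = 90.0 kJ mol⁻¹, ΔH2 = −65.0 kJ mol⁻¹)
    Z → E (k3 = 3.2 h⁻¹, Ea3 = 80.0 kJ mol⁻¹)
    (constants at 20 °C)

- the list of constants is for 20 °C, to be carried to other temperatures by the activation energies and enthalpies

1. the flask with the highest amount of E, in percent of the Z charged ("all alike" if they lie within 1.5 percentage points) (delta / theta / eta / all alike)
2. final E, as a percentage of the Z charged, in delta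
3. final E, as a percentage of the Z charged, in theta
4. final E, as a percentage of the Z charged, in eta

The line E → D is the way out of E, so we start there. It is first order, and in delta E lives 3.57 h on average. So the delta run holds 0.840 lifetimes of E, and this count of lifetimes, the rate constant of E → D times the time, is what we carry.

The line D ⇌ G lies beyond E, and E → D has no way back, so we set it aside.

The line Z → E feeds E, and in delta it is 11.4 times faster than E → D. In delta Z is half gone in 0.217 h, so we treat the filling as over early. E then decays, with a small correction g, the constant of Z → E over the difference of the two constants, here 1.10. As a fraction of the charge, E is g times e to the minus the count, which gives 47.3 % in delta.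

But E → D speeds up with temperature. It runs 16.5 times faster in theta and 181 times faster in eta. The counts become 13.9 and 152. Leaving g aside, we get <0.001 % in theta and <0.001 % in eta. Our choice is delta.

The forecast names delta, with 47.3 % in delta, <0.001 % in theta and 0 % in eta. Its ground is that “after 3 h E is essentially gone in both warmer flasks”.

The simulation gives delta, with 47.3 % in delta, 0 % in theta and 0 % in eta. So the E of delta is a point on a falling curve, for it stands at 0.0246 % after 30.0 h. In theta, Z → E has a constant of 42.2 h⁻¹, so g there is 1.12. Half the theta run holds 6.95 lifetimes, and the count gives 0.109 % of the charge as E. The theta flask held 0.109 % at 1.50 h.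

The numbers are assumed; the flask was simulated.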